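## Retrosynthetic overview

1. Feature: in the ten-membered carbocycle C1–C10, the C5 ketone, the C7–C8 bond (the lactone fusion) and the C9/C10 diol (read as an E C9=C10 alkene) are the carbonyl, the new σ-bond and the new alkene of an oxy-Cope product. The C6 oxygen is the trapped enolate.
2. Target ⇒ C2 desilylation, C9 angelate, syn-dihydroxylation of C9=C10, oxidative closure of the γ-lactone (O8–C12), C6 isobutyrate ⇒ a 6-hydroxy-(E)-cyclodec-9-en-5-one carrying O8 and O12 as PMB ethers.
3. Cyclodecenone ⇒ anionic oxy-Cope ring expansion with hydroxylation of the enolate ⇒ trans-1,2-dialkenylcyclohexanol (ring C5, C4, C3, C2, C1, C10).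
4. Cyclohexanol ⇒ dienylcerium reagent (C6, C7, C11–C13) + 2-alkenyl-2,6-dimethyl-4-silyloxycyclohexanone ⇒ Pd-catalysed decarboxylative allylation of an enol carbonate made by desymmetrising a meso ketone ⇒ 2,6-dimethyl-1,4-benzoquinone.
5. Ring order: six-membered carbocycle (from the quinone), then the ten-membered carbocycle (by expansion), then the γ-lactone.

Key step: step 14

## Remarks on the chemistry (assumptions)

- Germacrane numbering (C1–C10 ring, C11–C13 lactone carbons) is used for all intermediates, including the cyclohexanes.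
- An enol carbonate made with an achiral base is racemic at C2 and C4, and a chiral Pd catalyst would then give two diastereomers. The meso ketone is therefore desymmetrised first, and the Pd catalyst is used in the matched sense.
- The sense of the enantiotopic deprotonation in step 5 is assigned by analogy with 4-tert-butylcyclohexanone, where the (R,R)-amide gives the (S)-enol derivative. If the 2,6-dimethyl ketone responds in the opposite sense, the (R,R)-amine is used instead.
- C12 carries its oxygen (as a PMB ether) from the dienyl fragment onwards. An isopropenyl group could not be told apart reliably from the C9=C10 alkene by OsO4 or by allylic oxidants.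
- Alkoxymethylene ylides give E/Z mixtures, and a Z enol ether would invert C8. The enol ether is therefore built stereospecifically from an E-alkenylboronate.
- The target is taken as the open 2-hydroxy-5-ketone that is drawn. Any 2,5-hemiketal formed on desilylation would be its ring-chain tautomer, in equilibrium with it.

## Route

Step 1
Reactants: 1 2,6-dimethyl-1,4-benzoquinone
Product: 2 2,6-dimethylcyclohexane-1,4-diol (mixture of stereoisomers)
Conditions: H2 (80 bar), 5% Rh/Al2O3, EtOH, 60 °C
Reagents that add atoms: none
Why: Heterogeneous catalytic hydrogenation reduces the quinone to the hydroquinone and then saturates the arene, rhodium on alumina keeping C–O hydrogenolysis low, and the stereoisomer mixture does not matter because step 2 erases both carbinol centres and equilibrates both methyl centres.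

Step 2
Reactants: 2 2,6-dimethylcyclohexane-1,4-diol
Product: 3 cis-2,6-dimethylcyclohexane-1,4-dione (meso)
Conditions: CrO3, H2SO4, acetone, 0 °C; then K2CO3 (cat.), MeOH, 25 °C
Reagents that add atoms: none
Why: Jones oxidation converts both secondary alcohols, including the hindered one between the methyl groups, and base equilibration through the C5 enolate places both methyl groups equatorial, which sets the cis relationship of C4 and C10.

Step 3
Reactants: 3 cis-2,6-dimethylcyclohexane-1,4-dione
Product: 4 (2R,4s,6S)-4-hydroxy-2,6-dimethylcyclohexanone (meso; hydroxyl trans to both methyl groups)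
Conditions: L-Selectride (1.0 equiv), THF, −78 °C; then H2O
Reagents that add atoms: none
Why: In this chemo- and diastereoselective hydride reduction the bulky trialkylborohydride takes the unflanked C2 carbonyl rather than the C5 carbonyl between two methine carbons and approaches it equatorially, so the C2 hydroxyl comes out axial, trans to the two equatorial methyl groups.

Step 4
Reactants: 4 (2R,4s,6S)-4-hydroxy-2,6-dimethylcyclohexanone
Product: 5 (2R,4s,6S)-4-(tert-butyldimethylsilyloxy)-2,6-dimethylcyclohexanone (meso)
Conditions: TBSCl, imidazole, DMF, 25 °C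
Reagents that add atoms: tert-butyldimethylsilyl chloride, CC(C)(C)[Si](C)(C)Cl
Why: Imidazole-promoted silylation protects the only hydroxyl under conditions too mild to disturb the α-methyl centres, and the ether lasts until the final step.

Step 5
Reactants: 5 meso silyloxy ketone; 6 allyl chloroformate
Product: 8 allyl (4S,6S)-4-(tert-butyldimethylsilyloxy)-2,6-dimethylcyclohex-1-en-1-yl carbonate, via lithium enolate 7 (not isolated)
Conditions: (S,S)-bis(1-phenylethyl)amine·HCl (1.2 equiv), n-BuLi (2.4 equiv), THF, −78 → 0 °C; 5, −100 °C; then 6, −100 → −40 °C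
Reagents that add atoms: none
Why: In this chiral lithium amide desymmetrisation the twofold-symmetric amide–LiCl aggregate removes the axial hydrogen on C10 rather than its enantiotopic partner on C4, which makes C2 and C4 defined stereocentres (2S,4S), and the hindered tetrasubstituted enolate is acylated on oxygen by the chloroformate.

Step 6
Reactants: 8 allyl enol carbonate
Product: 9 (2S,4S,6S)-2-allyl-4-(tert-butyldimethylsilyloxy)-2,6-dimethylcyclohexanone
Conditions: Pd2(dba)3 (2.5 mol %), (R)-t-BuPHOX (6.25 mol %), THF, 25 °C
Reagents that add atoms: none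
Why: In this decarboxylative asymmetric allylic alkylation (Tsuji–Trost type) ionisation and loss of CO2 give an allylpalladium enolate that recombines at C10, and the ligand enantiomer that gives (R)-2-allyl-2-methylcyclohexanone in the parent series delivers allyl to the face anti to the pseudoaxial C4 methyl group (matched case, descriptor S only because C1 outranks allyl), while the neutral medium leaves C4 intact and the minor enantiomer of 8 is diverted to a separable diastereomer.

Step 7
Reactants: 9 allyl ketone
Product: 10 (2R,4S,6S)-4-(tert-butyldimethylsilyloxy)-2,6-dimethyl-2-[(E)-prop-1-enyl]cyclohexanone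
Conditions: RuHCl(CO)(PPh3)3 (5 mol %), toluene, 90 °C
Reagents that add atoms: none
Why: Ruthenium hydride alkene isomerisation (hydrometalation and β-hydride elimination) moves the double bond by one position and must stop there because C10 is quaternary, and the base-free medium does not epimerise C4.

Step 8
Reactants: 10 propenyl ketone
Product: 11 (1R,3S,5S)-5-(tert-butyldimethylsilyloxy)-1,3-dimethyl-2-oxocyclohexanecarbaldehyde
Conditions: O3, CH2Cl2, −78 °C; then PPh3, −78 → 25 °C
Reagents that add atoms: ozone, [O-][O+]=O
Why: Ozonolysis with reductive work-up cleaves the only alkene to the C9 aldehyde, and the non-enolisable β-keto aldehyde is kept away from alcohols and base to avoid deformylation.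

Step 9
Reactants: 11 keto aldehyde; 12 2-(dichloromethyl)-4,4,5,5-tetramethyl-1,3,2-dioxaborolane
Product: 13 (2R,4S,6S)-4-(tert-butyldimethylsilyloxy)-2,6-dimethyl-2-[(E)-2-(4,4,5,5-tetramethyl-1,3,2-dioxaborolan-2-yl)ethenyl]cyclohexanone
Conditions: CrCl2 (8 equiv), LiI (4 equiv), THF, 25 °C
Reagents that add atoms: none
Why: In this Takai-type olefination divalent chromium turns the dihalomethylboronate into a geminal dichromium reagent that adds to the aldehyde but not to the hindered ketone, and elimination gives the E-alkenylboronate (C9=C8) under non-basic conditions.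

Step 10
Reactants: 13 E-alkenylboronate; 14 4-methoxybenzyl alcohol
Product: 15 (2R,4S,6S)-4-(tert-butyldimethylsilyloxy)-2-[(E)-2-(4-methoxybenzyloxy)ethenyl]-2,6-dimethylcyclohexanone
Conditions: Cu(OAc)2 (2 equiv), Et3N (4 equiv), 4 Å MS, 14 as solvent, 25 °C
Reagents that add atoms: none
Why: Chan–Lam-type oxidative C–O coupling of an alkenylboronate with an alcohol proceeds by boron-to-copper transmetalation and reductive elimination with retention of the E geometry, and triethylamine at room temperature is too weak a base to epimerise C4.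

Step 11
Reactants: 14 4-methoxybenzyl alcohol; 16 2,3-dibromopropene
Product: 17 1-[(2-bromoallyloxy)methyl]-4-methoxybenzene
Conditions: NaH, THF/DMF, 0 → 25 °C
Reagents that add atoms: none
Why: In this Williamson ether synthesis the alkoxide displaces the allylic bromide and leaves the vinylic bromide untouched.

Step 12
Reactants: 17 2-bromoallyl PMB ether; 18 (E)-1,2-bis(tributylstannyl)ethene (2.5 equiv)
Product: 19 (E)-tributyl[3-(4-methoxybenzyloxymethyl)buta-1,3-dienyl]stannane
Conditions: Pd(PPh3)4 (5 mol %), toluene, 90 °C
Reagents that add atoms: none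
Why: Stille cross-coupling of the vinylic bromide with one end of the distannane retains the E geometry, and the excess of 18 suppresses the second coupling.

Step 13
Reactants: 15 enol ether ketone; 19 dienylstannane
Product: 22 (1S,2R,4S,6S)-4-(tert-butyldimethylsilyloxy)-2-[(E)-2-(4-methoxybenzyloxy)ethenyl]-1-[(E)-3-(4-methoxybenzyloxymethyl)buta-1,3-dienyl]-2,6-dimethylcyclohexanol (alkenyl groups trans), via dienyllithium 20 (not isolated), via dienylcerium dichloride 21 (not isolated)
Conditions: 19, n-BuLi, THF, −78 °C; anhydrous CeCl3, −78 °C; then 15, −78 °C; aq. NH4Cl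
Reagents that add atoms: none
Why: Tin–lithium exchange with retention, transmetalation to the weakly basic organocerium reagent and 1,2-addition avoid enolisation at C4, and since the favoured chair of 15 has both methyl groups equatorial and the C10 alkenyl group axial, that group shields its own face and the nucleophile enters axially from the other, which sets C5 (S) with the two alkenyl groups trans.

Step 14
Reactants: 22 trans-1,2-dialkenylcyclohexanol
Product: 25 (2S,4S,6S,7S,8S,9E)-2-(tert-butyldimethylsilyloxy)-6-hydroxy-8-(4-methoxybenzyloxy)-7-[3-(4-methoxybenzyloxy)prop-1-en-2-yl]-4,10-dimethylcyclodec-9-en-5-one, via potassium alkoxide 23 (not isolated), via potassium enolate 24 (not isolated)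
Conditions: KH (1.3 equiv), 18-crown-6 (1.3 equiv), THF, 0 → 40 °C; then −78 °C, 2-(phenylsulfonyl)-3-phenyloxaziridine; AcOH, −78 °C
Reagents that add atoms: 2-(phenylsulfonyl)-3-phenyloxaziridine, O=S(=O)(c1ccccc1)N1OC1c1ccccc1
Why: KH and 18-crown-6 give the loosely paired C5 alkoxide 23, whose charge weakens the C5–C10 bond, and a concerted [3,3]-sigmatropic shift (anionic oxy-Cope rearrangement) forms C7–C8 as C5–C10 breaks and delivers the regiodefined C5–C6 enolate 24. The closest known reaction type is the alkoxide-accelerated expansion of trans-1,2-divinylcyclohexanols to (E)-cyclodec-5-enones with oxidation of the resulting enolate by an N-sulfonyloxaziridine or through its silyl ether. The ten-membered ring is not closed end to end but arises by four-carbon expansion of the six-membered ring, so neither high dilution nor the entropy cost of a macrocyclisation is involved. The trans alkenyl groups can react only from the diequatorial chair and only through one chair transition state fused to the cyclohexane like a trans-decalin, in which C1 and C4 are equatorial (hence the E C9=C10 alkene and the enolate with oxygen cis to C7) and the two E alkenes hold C11 on C7 and the PMB oxygen on C8 equatorial, so that the (5S,10R) configuration is transferred to C7 and C8 in the arrangement of the target. C6 is set by oxygen transfer to the outer face of the enolate, whose orientation is held by allylic 1,3-strain (H7 eclipses the C5–O bond, C8 lies inside the ring), which gives 6S. The step needs chair over boat, one enolate face and no C4/C6 proton scrambling, which are secured by the trans-dialkenyl geometry, by peripheral attack on the E-configured ring enolate and by the absence of a proton source before the −78 °C oxidation, the price being the ring flip into the chair with syn-diaxial C4 and C10 methyl groups, which is repaid as C5–C10 breaks.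

Step 15
Reactants: 25 6-hydroxy ketone; 26 isobutyric anhydride
Product: 27 (2S,4S,6S,7R,8S,9E)-6-isobutyrate of 25
Conditions: DMAP (cat.), pyridine, 0 → 25 °C
Reagents that add atoms: none
Why: DMAP-catalysed acyl transfer esterifies the only free hydroxyl, which marks C6 before any other oxygen is released and touches no stereocentre.

Step 16
Reactants: 27 bis-PMB ether
Product: 28 (2S,4S,6S,7R,8S,9E)-8,12-diol (8-hydroxy and 7-(3-hydroxyprop-1-en-2-yl) groups free; C6 isobutyrate and C2 silyl ether kept)
Conditions: DDQ (3 equiv), CH2Cl2/pH 7 buffer, 0 °C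
Reagents that add atoms: none
Why: Oxidative PMB cleavage with DDQ removes both electron-rich benzyl ethers in one operation, and the buffered medium spares the silyl ether, the ester and both alkenes.

Step 17
Reactants: 28 8,12-diol
Product: 31 (2S,4S,6S,7R,8S,9E)-α-methylene-γ-lactone (8,12-olide; C9=C10 alkene intact), via hydroxy enal 29 (not isolated), via lactol 30 (not isolated)
Conditions: TEMPO (20 mol %), PhI(OAc)2 (2.5 equiv), CH2Cl2, 25 °C
Reagents that add atoms: none
Why: In this oxoammonium-mediated oxidative lactonisation the primary allylic C12 alcohol is oxidised ahead of the secondary C8 carbinol, enal 29 closes with O8 in a 5-exo-trig mode to lactol 30, and a second oxidation gives the lactone, trans-fused because C7 and C8 are already fixed.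

Step 18
Reactants: 31 α-methylene lactone
Product: 32 (2S,4S,6S,7R,8R,9S,10S)-9,10-diol
Conditions: OsO4 (5 mol %), NMO, acetone/H2O, 0 °C
Reagents that add atoms: osmium tetroxide (catalytic oxygen carrier), O=[Os](=O)(=O)=O; N-methylmorpholine N-oxide, C[N+]1([O-])CCOCC1; water, O
Why: In this catalytic syn-dihydroxylation (Upjohn conditions) the strained, electron-rich trisubstituted E alkene reacts ahead of the electron-poor exocyclic methylene, osmium can reach only the outer face of the ring alkene, and allylic 1,3-strain between the C10 methyl group and C8 (H8 in the alkene plane, C7 inside, O8 outside) decides which face that is, so suprafacial addition to the E alkene sets 9S and 10S together.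

Step 19
Reactants: 32 9,10-diol; 33 angelic acid
Product: 35 2-O-(tert-butyldimethylsilyl) derivative of the target, via mixed anhydride 34 (not isolated)
Conditions: 33, 2,4,6-trichlorobenzoyl chloride, Et3N, toluene, 25 °C; then 32, 60 °C
Reagents that add atoms: none
Why: Yamaguchi-type mixed anhydride esterification run without DMAP transfers the angeloyl group without Z to E isomerisation, and only the secondary C9 hydroxyl reacts because the C10 hydroxyl is tertiary.

Step 20
Reactants: 35 2-O-silyl derivative of the target
Product: 36 target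
Conditions: HF·pyridine, pyridine/THF, 0 → 25 °C
Reagents that add atoms: none
Why: Buffered fluoride-mediated desilylation frees the C2 hydroxyl under non-basic conditions that avoid acyl migration, angelate isomerisation, epimerisation at C4 or C6 and conjugate addition to the methylene lactone.

## Compound list

1 | 2,6-dimethyl-1,4-benzoquinone | CC1=CC(=O)C=C(C)C1=O | starting material
2 | 2,6-dimethylcyclohexane-1,4-diol (stereoisomer mixture) | CC1CC(O)CC(C)C1O | intermediate
3 | cis-2,6-dimethylcyclohexane-1,4-dione (meso) | C[C@@H]1CC(=O)C[C@H](C)C1=O | intermediate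
4 | (2R,4s,6S)-4-hydroxy-2,6-dimethylcyclohexanone | C[C@@H]1C[C@@H](O)C[C@H](C)C1=O | intermediate
5 | (2R,4s,6S)-4-(tert-butyldimethylsilyloxy)-2,6-dimethylcyclohexanone | C[C@@H]1C[C@@H](O[Si](C)(C)C(C)(C)C)C[C@H](C)C1=O | intermediate
6 | allyl chloroformate | C=CCOC(=O)Cl | starting material
7 | lithium C5–C10 enolate of 5 (2S,4S) | CC1=C(O[Li])[C@@H](C)C[C@H](O[Si](C)(C)C(C)(C)C)C1 | intermediate
8 | allyl (4S,6S)-4-(tert-butyldimethylsilyloxy)-2,6-dimethylcyclohex-1-en-1-yl carbonate | CC1=C(OC(=O)OCC=C)[C@@H](C)C[C@H](O[Si](C)(C)C(C)(C)C)C1 | intermediate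
9 | (2S,4S,6S)-2-allyl-4-(tert-butyldimethylsilyloxy)-2,6-dimethylcyclohexanone | C[C@]1(CC=C)C[C@@H](O[Si](C)(C)C(C)(C)C)C[C@H](C)C1=O | intermediate
10 | (2R,4S,6S)-4-(tert-butyldimethylsilyloxy)-2,6-dimethyl-2-[(E)-prop-1-enyl]cyclohexanone | C[C@]1(/C=C/C)C[C@@H](O[Si](C)(C)C(C)(C)C)C[C@H](C)C1=O | intermediate
11 | (1R,3S,5S)-5-(tert-butyldimethylsilyloxy)-1,3-dimethyl-2-oxocyclohexanecarbaldehyde | C[C@]1(C=O)C[C@@H](O[Si](C)(C)C(C)(C)C)C[C@H](C)C1=O | intermediate
12 | 2-(dichloromethyl)-4,4,5,5-tetramethyl-1,3,2-dioxaborolane | ClC(Cl)B1OC(C)(C)C(C)(C)O1 | starting material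
13 | E-alkenyl pinacol boronate ketone (2R,4S,6S) | C[C@]1(/C=C/B2OC(C)(C)C(C)(C)O2)C[C@@H](O[Si](C)(C)C(C)(C)C)C[C@H](C)C1=O | intermediate
14 | 4-methoxybenzyl alcohol | COc1ccc(CO)cc1 | starting material
15 | E-PMB enol ether ketone (2R,4S,6S) | C[C@]1(/C=C/OCc2ccc(OC)cc2)C[C@@H](O[Si](C)(C)C(C)(C)C)C[C@H](C)C1=O | intermediate
16 | 2,3-dibromopropene | C=C(Br)CBr | starting material
17 | 1-[(2-bromoallyloxy)methyl]-4-methoxybenzene | C=C(Br)COCc1ccc(OC)cc1 | intermediate
18 | (E)-1,2-bis(tributylstannyl)ethene | CCCC[Sn](CCCC)(CCCC)/C=C/[Sn](CCCC)(CCCC)CCCC | starting material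
19 | (E)-tributyl[3-(4-methoxybenzyloxymethyl)buta-1,3-dienyl]stannane | CCCC[Sn](CCCC)(CCCC)/C=C/C(=C)COCc1ccc(OC)cc1 | intermediate
20 | (E)-3-(4-methoxybenzyloxymethyl)buta-1,3-dienyllithium | [Li]/C=C/C(=C)COCc1ccc(OC)cc1 | intermediate
21 | (E)-3-(4-methoxybenzyloxymethyl)buta-1,3-dienylcerium dichloride | Cl[Ce](Cl)/C=C/C(=C)COCc1ccc(OC)cc1 | intermediate
22 | trans-1,2-dialkenylcyclohexanol (1S,2R,4S,6S), key-step precursor | C[C@]1(/C=C/OCc2ccc(OC)cc2)C[C@@H](O[Si](C)(C)C(C)(C)C)C[C@H](C)[C@]1(O)/C=C/C(=C)COCc1ccc(OC)cc1 | intermediate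
23 | potassium alkoxide of 22 | [K+].C[C@]1(/C=C/OCc2ccc(OC)cc2)C[C@@H](O[Si](C)(C)C(C)(C)C)C[C@H](C)[C@]1([O-])/C=C/C(=C)COCc1ccc(OC)cc1 | intermediate
24 | potassium C5–C6 enolate of the ten-membered ring (O cis to C7, 9E) | [K+].[O-]/C1=C\[C@H](C(=C)COCc2ccc(OC)cc2)[C@@H](OCc2ccc(OC)cc2)/C=C(C)/C[C@@H](O[Si](C)(C)C(C)(C)C)C[C@@H]1C | intermediate
25 | 6-hydroxy-(E)-cyclodec-9-en-5-one (2S,4S,6S,7S,8S), key-step product | C=C(COCc3ccc(OC)cc3)[C@@H]1[C@@H](OCc2ccc(OC)cc2)/C=C(C)/C[C@@H](O[Si](C)(C)C(C)(C)C)C[C@H](C)C(=O)[C@H]1O | intermediate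
26 | isobutyric anhydride | CC(C)C(=O)OC(=O)C(C)C | starting material
27 | 6-isobutyrate of 25 | C=C(COCc3ccc(OC)cc3)[C@@H]1[C@@H](OCc2ccc(OC)cc2)/C=C(C)/C[C@@H](O[Si](C)(C)C(C)(C)C)C[C@H](C)C(=O)[C@H]1OC(=O)C(C)C | intermediate
28 | 8,12-diol | C=C(CO)[C@@H]1[C@@H](O)/C=C(C)/C[C@@H](O[Si](C)(C)C(C)(C)C)C[C@H](C)C(=O)[C@H]1OC(=O)C(C)C | intermediate
29 | 8-hydroxy-12-enal | C=C(C=O)[C@@H]1[C@@H](O)/C=C(C)/C[C@@H](O[Si](C)(C)C(C)(C)C)C[C@H](C)C(=O)[C@H]1OC(=O)C(C)C | intermediate
30 | 8,12-lactol (C12 epimers) | C/C1=C\[C@@H]2OC(O)C(=C)[C@H]2[C@H](OC(=O)C(C)C)C(=O)[C@@H](C)C[C@H](O[Si](C)(C)C(C)(C)C)C1 | intermediate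
31 | α-methylene-γ-lactone with the E C9=C10 alkene | C/C1=C\[C@@H]2OC(=O)C(=C)[C@H]2[C@H](OC(=O)C(C)C)C(=O)[C@@H](C)C[C@H](O[Si](C)(C)C(C)(C)C)C1 | intermediate
32 | (9S,10S)-9,10-diol | C=C1C(=O)O[C@@H]2[C@@H]1[C@H](OC(=O)C(C)C)C(=O)[C@@H](C)C[C@H](O[Si](C)(C)C(C)(C)C)C[C@](C)(O)[C@H]2O | intermediate
33 | angelic acid, (Z)-2-methylbut-2-enoic acid | C/C=C(/C)C(=O)O | starting material
34 | angelic 2,4,6-trichlorobenzoic anhydride | C/C=C(/C)C(=O)OC(=O)c1c(Cl)cc(Cl)cc1Cl | intermediate
35 | 2-O-(tert-butyldimethylsilyl) derivative of the target | C=C1C(=O)O[C@@H]2[C@@H]1[C@H](OC(=O)C(C)C)C(=O)[C@@H](C)C[C@H](O[Si](C)(C)C(C)(C)C)C[C@](C)(O)[C@H]2OC(=O)/C(C)=C\C | intermediate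
36 | target (2S,4S,6S,7R,8R,9S,10S) | C=C1C(=O)O[C@@H]2[C@@H]1[C@H](OC(=O)C(C)C)C(=O)[C@@H](C)C[C@H](O)C[C@](C)(O)[C@H]2OC(=O)/C(C)=C\C | target

## Step count and risks

Total step count: 20. Longest linear sequence: 18 (steps 1–10 and 13–20). Steps 11 and 12 build the dienyl fragment.

**Step 14 (ring expansion with enolate hydroxylation).**
- What may go wrong: oxygen transfer to the hindered potassium enolate may be slow or may lack facial selectivity. The enolate may also add to the sulfonimine that is released, or exchange protons between C6 and C4 during a sluggish oxidation.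
- Fallback, from 22 back to 25: rearrangement and oxygenation are separated. The alkoxide rearrangement is run as before, but enolate 24 is captured on oxygen with TMSCl to give the isolable trimethylsilyl enol ether F1.
- Rubottom oxidation of this most electron-rich alkene with one equivalent of dimethyldioxirane at −78 °C, again from the outer face, gives the α-trimethylsilyloxy ketone F2.
- Aqueous citric acid then releases 25.

**Step 5 (desymmetrisation).**
- What may go wrong: the axial silyloxy group stands on the same face as the two axial α-hydrogens. Deprotonation by the bulky chiral amide may therefore be slow or may discriminate poorly between C10 and C4.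
- Fallback, from 5 back to 9: absolute control is moved entirely to the palladium catalyst. LDA deprotonates 5 without selection, giving 7 together with the mirror-image lithium enolate F3. Allyl chloroformate 6 converts the pair into 8 together with the mirror-image enol carbonate F4.
- The racemate is submitted to the Pd2(dba)3/(R)-t-BuPHOX conditions of step 6. Catalyst control then makes the reaction stereodivergent: 8 gives 9, and F4 gives the diastereomeric (2S,4R,6R)-allyl ketone F5.
- F5 is removed by chromatography, at the cost of half of the material.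

**Step 13 (dienyl addition).**
- What may go wrong: addition through the minor chair of 15 would erode the facial selectivity and give the cis-dialkenyl carbinol. Enolisation would return ketone with a scrambled C4.
- Fallback, from 15 and 17 back to 22: the branched sp2 nucleophile is replaced by a rod-shaped sp nucleophile, and the E alkene is made afterwards. Sonogashira coupling of 17 with trimethylsilylacetylene gives the silylated enyne F6, and K2CO3 in MeOH gives the terminal enyne F7.
- n-BuLi gives the lithium acetylide F8. It adds to 15 with the strong axial preference of acetylides, giving the tertiary propargylic alcohol F9.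
- Hydroxyl-directed trans-hydroalumination with Red-Al followed by protonolysis converts the alkyne into the E C6=C7 alkene of 22.

## Further compounds

F1 | step 14 | trimethylsilyl enol ether of the ring-expanded ketone (O cis to C7, 9E) | C[Si](C)(C)O/C1=C\[C@H](C(=C)COCc2ccc(OC)cc2)[C@@H](OCc2ccc(OC)cc2)/C=C(C)/C[C@@H](O[Si](C)(C)C(C)(C)C)C[C@@H]1C
F2 | step 14 | 6-O-trimethylsilyl ether of 25 | C=C(COCc3ccc(OC)cc3)[C@@H]1[C@@H](OCc2ccc(OC)cc2)/C=C(C)/C[C@@H](O[Si](C)(C)C(C)(C)C)C[C@H](C)C(=O)[C@H]1O[Si](C)(C)C
F3 | step 5 | enantiomer of lithium enolate 7 | CC1=C(O[Li])[C@H](C)C[C@@H](O[Si](C)(C)C(C)(C)C)C1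
F4 | step 5 | allyl (4R,6R)-4-(tert-butyldimethylsilyloxy)-2,6-dimethylcyclohex-1-en-1-yl carbonate | CC1=C(OC(=O)OCC=C)[C@H](C)C[C@@H](O[Si](C)(C)C(C)(C)C)C1
F5 | step 5 | (2S,4R,6R)-2-allyl-4-(tert-butyldimethylsilyloxy)-2,6-dimethylcyclohexanone | C[C@]1(CC=C)C[C@H](O[Si](C)(C)C(C)(C)C)C[C@@H](C)C1=O
F6 | step 13 | 1-methoxy-4-{[2-methylene-4-(trimethylsilyl)but-3-ynyloxy]methyl}benzene | C=C(C#C[Si](C)(C)C)COCc1ccc(OC)cc1
F7 | step 13 | 1-methoxy-4-[(2-methylenebut-3-ynyloxy)methyl]benzene | C=C(C#C)COCc1ccc(OC)cc1
F8 | step 13 | lithium acetylide of F7 | [Li]C#CC(=C)COCc1ccc(OC)cc1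
F9 | step 13 | tertiary propargylic alcohol (C6≡C7 analogue of 22) | C[C@]1(/C=C/OCc2ccc(OC)cc2)C[C@@H](O[Si](C)(C)C(C)(C)C)C[C@H](C)[C@]1(O)C#CC(=C)COCc1ccc(OC)cc1
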